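The vessel holds 1.5 M substrate with 1.05 equiv of coupling partner while base is pumped in, so substrate is the limiting reagent and you keep its ledger. Possible steps are a plain coupling of substrate and partner to product and by-product, a by-product-assisted version of it, capture of by-product by base as salt, and a reversible slide of substrate into the dormant form.

| flask | substrate | coupling partner | base | remark | time |
|---|---|---|---|---|---|
| beta | 1.5 M | 1.05 equiv | 0.10 equiv (fed, over 2.0 h) | the very flask that is asked about, followed so far |  |
| epsilon | 1.5 M | 1.05 equiv | 0.050 equiv (fed, over 2.0 h) | run made earlier |  |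
| flask | 1.5 M | 1.05 equiv | 0.100 equiv (fed, over 2.0 h) |  | 2.0 h |

| run | time / min | product / % | substrate / % | dormant form / % |
|---|---|---|---|---|
| beta | 2.00 | 0 | 95 | 5 |
| beta | 3.00 | 1 | 93 | 7 |
| beta | 5.00 | 0 | 89 | 11 |
| beta | 8.00 | 4 | 84 | 16 |
| beta | 15.0 | 0 | 71 | 28 |
| beta | 25.0 | 1 | 61 | 37 |
| epsilon | 20.0 | 0 | 64 | 34 |
| epsilon | 40.0 | 1 | 49 | 48 |
| epsilon | 60.0 | 4 | 41 | 55 |
| epsilon | 80.0 | 1 | 38 | 63 |
| epsilon | 90.0 | 1 | 38 | 60 |
| epsilon | 120 | 0 | 33 | 66 |

(standard deviation of a reading: 1.5 percentage points)

- steps thought possible: substrate + coupling partner + by-product -> product + 2 by-product; substrate + coupling partner -> product + by-product; base + by-product <-> salt; substrate <-> dormant form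

1. concentration of product at 2.0 h, in M
2. concentration of substrate at 2.0 h, in M
3. concentration of dormant form at 2.0 h, in M

First entry, substrate. The late epsilon readings give a plateau share of 36.3%, and the beta reading at 25.0 min then gives a relaxation constant of 0.0379 min⁻¹. My reckoning therefore puts [substrate] in this flask at 0.555 M at 2.0 h.

Second entry, product. Take rate = k[substrate][coupling partner], with [coupling partner] held at its charge, the reagent in excess. Integrating needs the substrate exposure, the time integral of [substrate] over its charge: plateau share times time, plus the share relaxed away by then over the relaxation constant. For this flask it is 1.00 h. The epsilon product readings sum to 7.00% against summed exposures of 3.91 h, so k reads 0.0114 M⁻¹ h⁻¹, a rough reading, with each reading good to 1.5 percentage points. I ignore the assisted step because this flask's feed, 0.0750 M h⁻¹ of base, outruns the starting by-product rate, 0.0269 M h⁻¹. Product comes to 0.0269 M.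

Third entry, dormant form, closes the books at 0.918 M.

The forecast says 0.012 M product, 0.51 M substrate and 0.98 M dormant form: “By-product is evidently being trapped by the fed base, so beta, with double the feed, should stay quiet too.” My product stands above its figure.

    substrate + coupling partner + by-product → product + 2 by-product (k = 0.480 M⁻² h⁻¹)
    substrate + coupling partner → product + by-product (k = 0.0160 M⁻¹ h⁻¹)
    base + by-product ⇌ salt, settled at all times (K = 24000 M⁻¹)
    substrate ⇌ dormant form (K = 1.80, k = 1.40 h⁻¹)

The flask gives 0.0370 M product, 0.531 M substrate and 0.932 M dormant form. At 0.305 h the forward slide to dormant form uses substrate 56 times as fast as the plain coupling. At that moment the half-life of substrate by that coupling, 28 h, is long against the 2.0 h of this flask. Dividing the flask's product by its exposure and charges reads k as 0.0156 M⁻¹ h⁻¹. With the same exposure, the neighbour flask at 0.260 equiv of coupling partner reckons to 0.00913 M, and it holds 0.00926 M.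

Readings and results are calculated with constants of no real substance; scatter was added.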